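**Plan**

- Retrosynthesis: after removal of the benzyl and silyl groups and return of the C3 CH2OH to an ester (one of a geminal pair), the tetrahydrofuran is cut at O1–C5 and C2–C3. This gives O-benzylvanillin (C2 and O1) and a cyclopropane-1,1-diester that holds C3, C4 and C5 as a three-membered ring; the cyclopropane is cut to an (E)-cinnamaldehyde and bromomalonate.
- Forward: O-benzylvanillin → enal → aminocatalytic cyclopropanation → reduction and silylation → Lewis-acid ring expansion of the cyclopropane by insertion of the C=O of a second molecule of O-benzylvanillin (three → five ring atoms) → dealkoxycarbonylation → benzylic equilibration → ester reduction and deprotection.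
- Enabling feature: in the cyclopropane the C1–C3 bond carries a 4-benzyloxy-3-methoxyphenyl donor on C3 and two ester acceptors on C1, so it heterolyses to a benzylic cation/malonate pair that takes up the aldehyde. The same aldehyde serves twice because the target is C2-symmetric.
- Stereochemistry: C4 (S) is the only centre made by asymmetric catalysis and is never touched again. C3 follows by epimerisation α to the ester, and C2 and C5 by acid equilibration of the two benzylic ether carbons, so the isomers formed on the way are funnelled into the all-trans ring.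

Key step: step 5

Remark: the target SMILES is read as the C2-symmetric all-trans (2R,3S,4S,5R) isomer. Compounds 1, 2, 4 and (R)-α,α-diphenylprolinol trimethylsilyl ether are taken as commercial.
Remark on locants: in the cyclopropanes C2 carries the formyl/CH2O group and C3 the aryl group; in the tetrahydrofurans C2 is the carbon delivered by the aldehyde and C5 the former cyclopropane C3.

**Route**

Step 1
Reactants: 1 4-(benzyloxy)-3-methoxybenzaldehyde; 2 (triphenylphosphoranylidene)acetaldehyde
Product: 3 (E)-3-[4-(benzyloxy)-3-methoxyphenyl]prop-2-enal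
Conditions: 2 (1.2 equiv), toluene, 90 °C
Reagents that add atoms: 2 (triphenylphosphoranylidene)acetaldehyde, O=CC=P(c1ccccc1)(c1ccccc1)c1ccccc1
Why: Wittig olefination with the stabilised formylmethylene ylide should give the (E)-enal, the conjugated electron-rich product reacting more slowly with the ylide than the starting aldehyde.

Step 2
Reactants: 3 (E)-3-[4-(benzyloxy)-3-methoxyphenyl]prop-2-enal; 4 dimethyl 2-bromomalonate
Product: 5 dimethyl (2S,3R)-3-[4-(benzyloxy)-3-methoxyphenyl]-2-formylcyclopropane-1,1-dicarboxylate (aryl and formyl trans)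
Conditions: (R)-α,α-diphenylprolinol trimethylsilyl ether (20 mol %), 2,6-lutidine (1.1 equiv), CH2Cl2, 0 °C → rt
Reagents that add atoms: 4 dimethyl 2-bromomalonate, COC(=O)C(Br)C(=O)OC
Why: Iminium-catalysed Michael addition of the bromomalonate to the E,s-trans iminium ion on the face anti to the CPh2OTMS group, then enamine α-alkylation (Michael-initiated ring closure), should give the trans-cyclopropane; the (R)-catalyst sets C3 as R and with it C2 as S.

Step 3
Reactants: 5 dimethyl (2S,3R)-3-[4-(benzyloxy)-3-methoxyphenyl]-2-formylcyclopropane-1,1-dicarboxylate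
Product: 6 dimethyl (2S,3R)-3-[4-(benzyloxy)-3-methoxyphenyl]-2-(hydroxymethyl)cyclopropane-1,1-dicarboxylate
Conditions: NaBH4, MeOH–CH2Cl2, −20 °C; pH 7 buffer; used without delay
Reagents that add atoms: none
Why: Chemoselective borohydride reduction of the aldehyde beside the malonate esters, kept cold and neutral so that the hydroxymethyl group does not lactonise onto the cis ester; no stereocentre is touched.

Step 4
Reactants: 6 dimethyl (2S,3R)-3-[4-(benzyloxy)-3-methoxyphenyl]-2-(hydroxymethyl)cyclopropane-1,1-dicarboxylate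
Product: 7 dimethyl (2S,3R)-3-[4-(benzyloxy)-3-methoxyphenyl]-2-{[(tert-butyldiphenylsilyl)oxy]methyl}cyclopropane-1,1-dicarboxylate
Conditions: TBDPSCl, imidazole, CH2Cl2, 0 °C → rt
Reagents that add atoms: tert-butyl(chloro)diphenylsilane (TBDPSCl), CC(C)(C)[Si](Cl)(c1ccccc1)c1ccccc1
Why: Imidazole-promoted silylation of the primary alcohol gives a Lewis-acid- and base-stable ether that blocks lactonisation (which would lock C3/C4 cis) and later participation of this oxygen.

Step 5
Reactants: 7 dimethyl (2S,3R)-3-[4-(benzyloxy)-3-methoxyphenyl]-2-{[(tert-butyldiphenylsilyl)oxy]methyl}cyclopropane-1,1-dicarboxylate; 1 4-(benzyloxy)-3-methoxybenzaldehyde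
Product: 8 dimethyl (2S,4S,5S)-2,5-bis[4-(benzyloxy)-3-methoxyphenyl]-4-{[(tert-butyldiphenylsilyl)oxy]methyl}tetrahydrofuran-3,3-dicarboxylate (2-aryl, 4-CH2OSi and 5-aryl all cis)
Conditions: 1 (3 equiv), AlCl3 (20 mol %), CH2Cl2, 0 °C → rt
Reagents that add atoms: 1 4-(benzyloxy)-3-methoxybenzaldehyde, O=Cc1ccc(OCc2ccccc2)c(OC)c1
Why: AlCl3 chelates the geminal diester and polarises the C1–C3 bond of the donor–acceptor cyclopropane; the carbonyl oxygen of 1 attacks the aryl-bearing C3 in an SN2-like opening of the tight ion pair, and the resulting aluminium malonate/oxocarbenium zwitterion collapses by C–C bond formation (closest known type: the Lewis-acid-catalysed formal [3+2] annulation of aldehydes with 2-aryl- and 2,3-disubstituted cyclopropane-1,1-diesters, a ring expansion by C=O insertion). The tetrahydrofuran closes in a 5-(enolexo)-endo-trig, aldol-type mode, the malonate carbon adding to the oxocarbenium carbon through an envelope transition state. C5 is set by inversion at the former cyclopropane C3 (hence cis to the C4 CH2OSi group from the trans-cyclopropane), C2 by the envelope with both aryl groups pseudo-equatorial (2,5-cis), and C4 is carried over unchanged from 7. The step needs cleavage of the C1–C3 bond and not C1–C2, and retention at C4; the 4-benzyloxy-3-methoxyphenyl donor on C3 (against a CH2OSi group on C2) directs the heterolysis, and no bond to C4 is broken. The configurations at C2 and C5 need not be final here, because both benzylic ether centres are equilibrated in step 7.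

Step 6
Reactants: 8 dimethyl (2S,4S,5S)-2,5-bis[4-(benzyloxy)-3-methoxyphenyl]-4-{[(tert-butyldiphenylsilyl)oxy]methyl}tetrahydrofuran-3,3-dicarboxylate
Product: 10 methyl (2R,3R,4S,5S)-2,5-bis[4-(benzyloxy)-3-methoxyphenyl]-4-{[(tert-butyldiphenylsilyl)oxy]methyl}tetrahydrofuran-3-carboxylate (2,3-trans, 3,4-trans, 4,5-cis), via methyl (2R,4S,5S)-2,5-bis[4-(benzyloxy)-3-methoxyphenyl]-4-{[(tert-butyldiphenylsilyl)oxy]methyl}tetrahydrofuran-3-carboxylate as a mixture of C3 epimers 9 (not isolated)
Conditions: LiCl, H2O, DMSO, 150 °C; then NaOMe (0.3 equiv), MeOH–THF, rt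
Reagents that add atoms: none
Why: Krapcho dealkoxycarbonylation (chloride SN2 at O-methyl, decarboxylation, protonation) removes one ester, and methoxide then equilibrates the C3–H α to the remaining ester so that CO2Me lies trans to both the C2 aryl and the C4 CH2OSi group (thermodynamic control; ring opening by retro-oxa-Michael would be a disfavoured 5-endo process).

Step 7
Reactants: 10 methyl (2R,3R,4S,5S)-2,5-bis[4-(benzyloxy)-3-methoxyphenyl]-4-{[(tert-butyldiphenylsilyl)oxy]methyl}tetrahydrofuran-3-carboxylate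
Product: 11 methyl (2R,3R,4S,5R)-2,5-bis[4-(benzyloxy)-3-methoxyphenyl]-4-{[(tert-butyldiphenylsilyl)oxy]methyl}tetrahydrofuran-3-carboxylate (all-trans)
Conditions: BF3·OEt2 (1.5 equiv), CH2Cl2, −20 °C → rt
Reagents that add atoms: none
Why: Reversible Lewis-acid heterolysis of the p-alkoxybenzylic C5–O bond and reclosure (the BF3-promoted cis → trans epimerisation known for 2-aryl tetrahydrofuran lignans) should move the C5 aryl trans to the C4 substituent and give the thermodynamically favoured all-trans ring; C3 and C4 are not affected.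

Step 8
Reactants: 11 methyl (2R,3R,4S,5R)-2,5-bis[4-(benzyloxy)-3-methoxyphenyl]-4-{[(tert-butyldiphenylsilyl)oxy]methyl}tetrahydrofuran-3-carboxylate
Product: 12 [(2R,3S,4S,5R)-2,5-bis[4-(benzyloxy)-3-methoxyphenyl]-4-{[(tert-butyldiphenylsilyl)oxy]methyl}tetrahydrofuran-3-yl]methanol
Conditions: LiAlH4, THF, 0 °C
Reagents that add atoms: none
Why: Hydride reduction of the methyl ester to the primary alcohol; no stereocentre is touched (the C3 descriptor changes only by CIP priority) and the silyl and benzyl ethers are stable at 0 °C.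

Step 9
Reactants: 12 [(2R,3S,4S,5R)-2,5-bis[4-(benzyloxy)-3-methoxyphenyl]-4-{[(tert-butyldiphenylsilyl)oxy]methyl}tetrahydrofuran-3-yl]methanol
Product: 13 [(2R,3S,4S,5R)-2,5-bis[4-(benzyloxy)-3-methoxyphenyl]tetrahydrofuran-3,4-diyl]dimethanol
Conditions: TBAF, THF, rt
Reagents that add atoms: none
Why: Fluoride-mediated cleavage of the silyl ether under conditions that leave the aryl benzyl ethers and the ring untouched.

Step 10
Reactants: 13 [(2R,3S,4S,5R)-2,5-bis[4-(benzyloxy)-3-methoxyphenyl]tetrahydrofuran-3,4-diyl]dimethanol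
Product: 14 (+)-neoolivil, [(2R,3S,4S,5R)-2,5-bis(4-hydroxy-3-methoxyphenyl)tetrahydrofuran-3,4-diyl]dimethanol
Conditions: H2 (1 atm), 10% Pd/C, EtOAc–MeOH, rt, stopped at full conversion
Reagents that add atoms: none
Why: Hydrogenolysis of the two aryl benzyl ethers over Pd/C, which is expected to be much faster than hydrogenolysis of the hindered dibenzylic ring C–O bonds.

**Compound list**

1 | 4-(benzyloxy)-3-methoxybenzaldehyde | O=Cc1ccc(OCc2ccccc2)c(OC)c1 | starting material
2 | (triphenylphosphoranylidene)acetaldehyde | O=CC=P(c1ccccc1)(c1ccccc1)c1ccccc1 | starting material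
3 | (E)-3-[4-(benzyloxy)-3-methoxyphenyl]prop-2-enal | O=C/C=C/c1ccc(OCc2ccccc2)c(OC)c1 | intermediate
4 | dimethyl 2-bromomalonate | COC(=O)C(Br)C(=O)OC | starting material
5 | dimethyl (2S,3R)-3-[4-(benzyloxy)-3-methoxyphenyl]-2-formylcyclopropane-1,1-dicarboxylate | O=C[C@H]1[C@H](c2ccc(OCc3ccccc3)c(OC)c2)C1(C(=O)OC)C(=O)OC | intermediate
6 | dimethyl (2S,3R)-3-[4-(benzyloxy)-3-methoxyphenyl]-2-(hydroxymethyl)cyclopropane-1,1-dicarboxylate | OC[C@H]1[C@H](c2ccc(OCc3ccccc3)c(OC)c2)C1(C(=O)OC)C(=O)OC | intermediate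
7 | dimethyl (2S,3R)-3-[4-(benzyloxy)-3-methoxyphenyl]-2-{[(tert-butyldiphenylsilyl)oxy]methyl}cyclopropane-1,1-dicarboxylate | CC(C)(C)[Si](OC[C@H]1[C@H](c2ccc(OCc3ccccc3)c(OC)c2)C1(C(=O)OC)C(=O)OC)(c1ccccc1)c1ccccc1 | intermediate
8 | dimethyl (2S,4S,5S)-2,5-bis[4-(benzyloxy)-3-methoxyphenyl]-4-{[(tert-butyldiphenylsilyl)oxy]methyl}tetrahydrofuran-3,3-dicarboxylate | COc1cc([C@@H]2O[C@H](c3ccc(OCc4ccccc4)c(OC)c3)[C@H](CO[Si](c3ccccc3)(c3ccccc3)C(C)(C)C)C2(C(=O)OC)C(=O)OC)ccc1OCc1ccccc1 | intermediate
9 | methyl (2R,4S,5S)-2,5-bis[4-(benzyloxy)-3-methoxyphenyl]-4-{[(tert-butyldiphenylsilyl)oxy]methyl}tetrahydrofuran-3-carboxylate, mixture of C3 epimers | COc1cc([C@@H]2O[C@H](c3ccc(OCc4ccccc4)c(OC)c3)[C@H](CO[Si](c3ccccc3)(c3ccccc3)C(C)(C)C)C2C(=O)OC)ccc1OCc1ccccc1 | intermediate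
10 | methyl (2R,3R,4S,5S)-2,5-bis[4-(benzyloxy)-3-methoxyphenyl]-4-{[(tert-butyldiphenylsilyl)oxy]methyl}tetrahydrofuran-3-carboxylate | COc1cc([C@@H]2O[C@H](c3ccc(OCc4ccccc4)c(OC)c3)[C@H](CO[Si](c3ccccc3)(c3ccccc3)C(C)(C)C)[C@H]2C(=O)OC)ccc1OCc1ccccc1 | intermediate
11 | methyl (2R,3R,4S,5R)-2,5-bis[4-(benzyloxy)-3-methoxyphenyl]-4-{[(tert-butyldiphenylsilyl)oxy]methyl}tetrahydrofuran-3-carboxylate | COc1cc([C@@H]2O[C@@H](c3ccc(OCc4ccccc4)c(OC)c3)[C@H](CO[Si](c3ccccc3)(c3ccccc3)C(C)(C)C)[C@H]2C(=O)OC)ccc1OCc1ccccc1 | intermediate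
12 | [(2R,3S,4S,5R)-2,5-bis[4-(benzyloxy)-3-methoxyphenyl]-4-{[(tert-butyldiphenylsilyl)oxy]methyl}tetrahydrofuran-3-yl]methanol | COc1cc([C@@H]2O[C@@H](c3ccc(OCc4ccccc4)c(OC)c3)[C@H](CO[Si](c3ccccc3)(c3ccccc3)C(C)(C)C)[C@H]2CO)ccc1OCc1ccccc1 | intermediate
13 | [(2R,3S,4S,5R)-2,5-bis[4-(benzyloxy)-3-methoxyphenyl]tetrahydrofuran-3,4-diyl]dimethanol | COc1cc([C@@H]2O[C@@H](c3ccc(OCc4ccccc4)c(OC)c3)[C@H](CO)[C@H]2CO)ccc1OCc1ccccc1 | intermediate
14 | (+)-neoolivil, [(2R,3S,4S,5R)-2,5-bis(4-hydroxy-3-methoxyphenyl)tetrahydrofuran-3,4-diyl]dimethanol | COc1cc([C@@H]2O[C@@H](c3ccc(O)c(OC)c3)[C@H](CO)[C@H]2CO)ccc1O | target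

**Step count**

Total steps: 10. Longest linear sequence: 10 steps (1 → 14).

**Steps most likely to fail**

Step 5. The crowded trisubstituted cyclopropane may ionise without being captured by the aldehyde and be lost by elimination or oligomerisation, or the Lewis acid may strip the silyl ether so that the freed hydroxyl lactonises onto the cis ester. The fallback expands the same three-membered ring intramolecularly and brings in the second aryl group as a carbanion. It sets out from 7: heating with LiCl in wet DMSO at 150 °C (ring-opening lactonisation with loss of one ester) should give (4S,5R)-5-[4-(benzyloxy)-3-methoxyphenyl]-4-{[(tert-butyldiphenylsilyl)oxy]methyl}dihydrofuran-2(3H)-one F1. Enolate alkylation (LDA, benzyl chloromethyl ether, −78 °C) trans to the C4 substituent should give (3S,4S,5R)-5-[4-(benzyloxy)-3-methoxyphenyl]-3-[(benzyloxy)methyl]-4-{[(tert-butyldiphenylsilyl)oxy]methyl}dihydrofuran-2(3H)-one F2. Addition of 4-(benzyloxy)-3-methoxyphenyllithium (from 1-(benzyloxy)-4-bromo-2-methoxybenzene and n-BuLi) should give the hemiketal (3S,4S,5R)-2,5-bis[4-(benzyloxy)-3-methoxyphenyl]-3-[(benzyloxy)methyl]-4-{[(tert-butyldiphenylsilyl)oxy]methyl}tetrahydrofuran-2-ol F3. Reductive deoxygenation with Et3SiH/BF3·OEt2 (−78 °C → rt, with equilibration of the new benzylic centre) should give all-trans (2R,3S,4S,5R)-2,5-bis[4-(benzyloxy)-3-methoxyphenyl]-3-[(benzyloxy)methyl]-4-{[(tert-butyldiphenylsilyl)oxy]methyl}tetrahydrofuran F4. TBAF should give {(2R,3S,4S,5R)-2,5-bis[4-(benzyloxy)-3-methoxyphenyl]-4-[(benzyloxy)methyl]tetrahydrofuran-3-yl}methanol F5, and hydrogenolysis of its three benzyl ethers (H2, Pd(OH)2/C) comes back to the route at 14.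

Step 7. After ionisation at C5 the cation may not reclose: it can be trapped by the C2 aryl ring (para to its methoxy group) in a Friedel–Crafts cyclisation to an aryltetralin, or lose the C4 proton, or the equilibration may stall. The fallback replaces the ionic pathway by a radical one. It sets out from 10 and uses reversible hydrogen-atom abstraction at the benzylic α-oxy C–H bonds by a thiyl radical (polarity-reversal catalysis: triphenylsilanethiol 10 mol %, a thermal radical initiator, hydrocarbon solvent, 60–80 °C). This should equilibrate C5 (and C2) without generating a cation and comes back to the route at 11; no new compound is made.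

Step 2. The electron-rich enal is a sluggish iminium electrophile, and the product, a formylcyclopropane with a strong aryl donor, may be re-activated by the amine and ring-open, which would erode yield and enantiomeric purity. The fallback builds the cyclopropane by carbene transfer and avoids the free alcohol 6. It sets out from 3: Luche reduction (NaBH4, CeCl3·7H2O, MeOH, 0 °C) should give (E)-3-[4-(benzyloxy)-3-methoxyphenyl]prop-2-en-1-ol F6, and silylation (TBDPSCl, imidazole) should give tert-butyl{[(E)-3-[4-(benzyloxy)-3-methoxyphenyl]prop-2-en-1-yl]oxy}diphenylsilane F7. Copper(I)/chiral bis(oxazoline)-catalysed cyclopropanation of F7 with the phenyliodonium ylide of dimethyl malonate is stereospecific for the trans-cyclopropane from the E-alkene, with the ligand enantiomer chosen for the (2S,3R) product, and comes back to the route at 7.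

**Further compounds**

F1 | step 5 | (4S,5R)-5-[4-(benzyloxy)-3-methoxyphenyl]-4-{[(tert-butyldiphenylsilyl)oxy]methyl}dihydrofuran-2(3H)-one | O=C1O[C@@H](c2ccc(OCc3ccccc3)c(OC)c2)[C@H](CO[Si](c2ccccc2)(c2ccccc2)C(C)(C)C)C1
F2 | step 5 | (3S,4S,5R)-5-[4-(benzyloxy)-3-methoxyphenyl]-3-[(benzyloxy)methyl]-4-{[(tert-butyldiphenylsilyl)oxy]methyl}dihydrofuran-2(3H)-one | O=C1O[C@@H](c2ccc(OCc3ccccc3)c(OC)c2)[C@H](CO[Si](c2ccccc2)(c2ccccc2)C(C)(C)C)[C@H]1COCc1ccccc1
F3 | step 5 | (3S,4S,5R)-2,5-bis[4-(benzyloxy)-3-methoxyphenyl]-3-[(benzyloxy)methyl]-4-{[(tert-butyldiphenylsilyl)oxy]methyl}tetrahydrofuran-2-ol (mixture at C2) | COc1cc(C2(O)O[C@@H](c3ccc(OCc4ccccc4)c(OC)c3)[C@H](CO[Si](c3ccccc3)(c3ccccc3)C(C)(C)C)[C@H]2COCc2ccccc2)ccc1OCc1ccccc1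
F4 | step 5 | (2R,3S,4S,5R)-2,5-bis[4-(benzyloxy)-3-methoxyphenyl]-3-[(benzyloxy)methyl]-4-{[(tert-butyldiphenylsilyl)oxy]methyl}tetrahydrofuran | COc1cc([C@@H]2O[C@@H](c3ccc(OCc4ccccc4)c(OC)c3)[C@H](CO[Si](c3ccccc3)(c3ccccc3)C(C)(C)C)[C@H]2COCc2ccccc2)ccc1OCc1ccccc1
F5 | step 5 | {(2R,3S,4S,5R)-2,5-bis[4-(benzyloxy)-3-methoxyphenyl]-4-[(benzyloxy)methyl]tetrahydrofuran-3-yl}methanol | COc1cc([C@@H]2O[C@@H](c3ccc(OCc4ccccc4)c(OC)c3)[C@H](CO)[C@H]2COCc2ccccc2)ccc1OCc1ccccc1
F0 | step 7 | none | none
F6 | step 2 | (E)-3-[4-(benzyloxy)-3-methoxyphenyl]prop-2-en-1-ol | OC/C=C/c1ccc(OCc2ccccc2)c(OC)c1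
F7 | step 2 | tert-butyl{[(E)-3-[4-(benzyloxy)-3-methoxyphenyl]prop-2-en-1-yl]oxy}diphenylsilane | CC(C)(C)[Si](OC/C=C/c1ccc(OCc2ccccc2)c(OC)c1)(c1ccccc1)c1ccccc1
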